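## Retrosynthetic overview

1. The target is the 2,3-trans (2R,3R) 3-methoxyflavanone. It is traced back through debenzylation, O-methylation at C3 and benzylic oxidation at C4 to a 2,3-trans-3,4-cis flavan-3,4-diol, the syn-dihydroxylation product of a (2S)-flav-3-ene.
2. Feature the strategy rests on: C3 (OMe) and C4 (C=O) are adjacent oxygen-bearing carbons of ring C, so both come from one C3=C4 alkene. That alkene is closed by ring-closing metathesis between the vinyl group on C4a of ring A and the vinyl group on the C2 carbinol carbon.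
3. The diene is an aryl 1-arylallyl ether. Its C2–O1 bond and C2 configuration come from an iridium-catalysed, branched-selective asymmetric allylic etherification of a ring A 2-vinylphenoxide with a ring B cinnamyl carbonate.
4. Ring order: rings A and B are bought (3,4,5-trimethoxyphenol, methyl gallate); ring C is the only ring formed, in the metathesis step.

Key step: step 11

Assumption: the (Sa,Sc,Sc) enantiomer of the ligand L, O,O′-(1,1′-binaphthalene-2,2′-diyl) N,N-bis(1-phenylethyl)phosphoramidite, is taken to give the (S)-branched ether, by analogy with simple cinnamyl carbonates and phenoxides; if a model run shows the opposite sense, the (Ra,Rc,Rc) ligand is used.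

Remark on descriptors: the C2 descriptor changes from S to R at step 12 and the C3 descriptor from S to R at step 13 only because CIP priorities change; no bond at these centres is broken.

## Route

Step 1
Reactants: 1 methyl gallate (methyl 3,4,5-trihydroxybenzoate)
Product: 2 methyl 3,5-dihydroxy-4-methoxybenzoate
Conditions: MeI (1.05 equiv), Li2CO3 (1.1 equiv), DMF, 40 °C
Reagents that add atoms: iodomethane CI
Why: Williamson etherification in which the 4-hydroxyl, para to the ester and the most acidic of the three, is deprotonated preferentially by one equivalent of weak base and is methylated while the 3- and 5-hydroxyls stay free.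

Step 2
Reactants: 2 methyl 3,5-dihydroxy-4-methoxybenzoate
Product: 3 methyl 3,5-bis(benzyloxy)-4-methoxybenzoate
Conditions: BnBr (2.3 equiv), K2CO3 (3 equiv), DMF, 60 °C
Reagents that add atoms: benzyl bromide BrCc1ccccc1
Why: Williamson benzylation of both remaining phenols under standard conditions to which the methyl ester and the aryl methyl ether are inert.

Step 3
Reactants: 3 methyl 3,5-bis(benzyloxy)-4-methoxybenzoate
Product: 4 [3,5-bis(benzyloxy)-4-methoxyphenyl]methanol
Conditions: LiAlH4, THF, 0 °C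
Reagents that add atoms: none
Why: Hydride reduction of the benzoate ester to the benzylic alcohol, which leaves aryl benzyl and aryl methyl ethers untouched.

Step 4
Reactants: 4 [3,5-bis(benzyloxy)-4-methoxyphenyl]methanol
Product: 5 3,5-bis(benzyloxy)-4-methoxybenzaldehyde
Conditions: activated MnO2 (10 equiv), CH2Cl2, rt
Reagents that add atoms: none
Why: Heterogeneous MnO2 oxidation is selective for the benzylic alcohol and stops at the aldehyde.

Step 5
Reactants: 5 3,5-bis(benzyloxy)-4-methoxybenzaldehyde; 6 triethyl phosphonoacetate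
Product: 7 ethyl (2E)-3-[3,5-bis(benzyloxy)-4-methoxyphenyl]prop-2-enoate
Conditions: NaH, THF, 0 °C → rt
Reagents that add atoms: none
Why: Horner–Wadsworth–Emmons olefination of the aromatic aldehyde with the stabilised phosphonate anion gives the (E)-cinnamate through the thermodynamically preferred anti elimination pathway.

Step 6
Reactants: 7 ethyl (2E)-3-[3,5-bis(benzyloxy)-4-methoxyphenyl]prop-2-enoate
Product: 8 (2E)-3-[3,5-bis(benzyloxy)-4-methoxyphenyl]prop-2-en-1-ol
Conditions: DIBAL-H (i-Bu2AlH, 2.2 equiv), CH2Cl2, −78 °C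
Reagents that add atoms: none
Why: 1,2-Reduction of the α,β-unsaturated ester by the aluminium hydride at low temperature gives the allylic alcohol without touching the alkene or its geometry.

Step 7
Reactants: 8 (2E)-3-[3,5-bis(benzyloxy)-4-methoxyphenyl]prop-2-en-1-ol
Product: 9 (2E)-3-[3,5-bis(benzyloxy)-4-methoxyphenyl]prop-2-en-1-yl methyl carbonate
Conditions: ClCO2Me, pyridine, CH2Cl2, 0 °C
Reagents that add atoms: methyl chloroformate COC(=O)Cl
Why: Acylation of the primary allylic alcohol with the chloroformate installs the methyl carbonate leaving group needed for iridium-catalysed ionisation.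

Step 8
Reactants: 10 3,4,5-trimethoxyphenol
Product: 12 6-hydroxy-2,3,4-trimethoxybenzaldehyde, via aryliminium chloride 11 (not isolated)
Conditions: POCl3, DMF, 0 °C → rt; then ice/H2O
Reagents that add atoms: N,N-dimethylformamide CN(C)C=O; water O
Why: Vilsmeier–Haack formylation in which the chloroiminium electrophile attacks one of the two equivalent, strongly activated positions ortho to the hydroxyl, and water hydrolyses the iminium salt to the salicylaldehyde.

Step 9
Reactants: 12 6-hydroxy-2,3,4-trimethoxybenzaldehyde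
Product: 13 2-ethenyl-3,4,5-trimethoxyphenol (3,4,5-trimethoxy-2-vinylphenol)
Conditions: Ph3PCH3Br (2.6 equiv), KOtBu (2.5 equiv), THF, 0 °C → rt
Reagents that add atoms: methyltriphenylphosphonium bromide C[P+](c1ccccc1)(c1ccccc1)c1ccccc1.[Br-]
Why: Wittig methylenation with excess non-stabilised ylide, the first equivalent serving as base for the phenol, converts the aldehyde into the styrene, which is kept cold and free of acid and used at once because the electron-rich vinylphenol oligomerises easily.

Step 10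
Reactants: 13 2-ethenyl-3,4,5-trimethoxyphenol; 9 (2E)-3-[3,5-bis(benzyloxy)-4-methoxyphenyl]prop-2-en-1-yl methyl carbonate
Product: 15 1-{[(1S)-1-[3,5-bis(benzyloxy)-4-methoxyphenyl]prop-2-en-1-yl]oxy}-2-ethenyl-3,4,5-trimethoxybenzene, via lithium aryloxide 14 (not isolated)
Conditions: 13 (1.5 equiv), n-BuLi (1.5 equiv), THF, 0 °C; then 9, [Ir(cod)Cl]2 (2 mol%), (Sa,Sc,Sc)-L (4 mol%, catalyst pre-formed with n-PrNH2), THF, rt
Reagents that add atoms: none
Why: Iridium-catalysed asymmetric allylic etherification in which the cyclometalated iridium phosphoramidite complex ionises the linear carbonate to a π-allyl complex that the aryloxide attacks at the aryl-substituted terminus, giving the branched ether with the C2 centre set as (S) by the ligand configuration.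

Step 11
Reactants: 15 1-{[(1S)-1-[3,5-bis(benzyloxy)-4-methoxyphenyl]prop-2-en-1-yl]oxy}-2-ethenyl-3,4,5-trimethoxybenzene
Product: 16 (2S)-2-[3,5-bis(benzyloxy)-4-methoxyphenyl]-5,6,7-trimethoxy-2H-chromene
Conditions: second-generation Grubbs catalyst RuCl2(=CHPh)(H2IMes)(PCy3) (3 mol%), 1,4-benzoquinone (10 mol%), degassed CH2Cl2 (0.01 M), 40 °C; then ethyl vinyl ether; filtration through Et3N-deactivated silica
Reagents that add atoms: none
Why: Ring-closing olefin metathesis: the ruthenium benzylidene exchanges onto the less hindered allylic vinyl group of 15, the new alkylidene adds intramolecularly to the ring A styrene through a ruthenacyclobutane, and cycloreversion expels ethene and forms the C3=C4 bond. The closest known reaction type is the ring-closing metathesis of 2-vinylaryl allyl ethers to 2H-chromenes. Ring C closes as a six-membered ring because O1 and the C8a–C4a edge of ring A already hold the two alkenes ortho to one another, so cyclisation outruns cross-metathesis at this dilution. No stereocentre is created, and C2, set in step 10, is a spectator because neither its C–O nor its C–H bond is touched. The step needs chemoselectivity for the two terminal alkenes, which are the only alkenes present, and freedom from double-bond migration in the allylic ether, which 1,4-benzoquinone secures by intercepting ruthenium hydrides; the acid-labile, doubly activated C2–O1 bond of the product is protected by a base-washed work-up.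

Step 12
Reactants: 16 (2S)-2-[3,5-bis(benzyloxy)-4-methoxyphenyl]-5,6,7-trimethoxy-2H-chromene
Product: 17 (2R,3S,4S)-2-[3,5-bis(benzyloxy)-4-methoxyphenyl]-5,6,7-trimethoxy-3,4-dihydro-2H-chromene-3,4-diol
Conditions: OsO4 (3 mol%), N-methylmorpholine N-oxide (1.5 equiv), acetone/H2O (8:1), 0 °C → rt
Reagents that add atoms: osmium tetroxide O=[Os](=O)(=O)=O; N-methylmorpholine N-oxide C[N+]1([O-])CCOCC1; water O
Why: Catalytic osmium tetroxide syn-dihydroxylation with an amine oxide reoxidant, in which the [3+2] addition occurs on the face of the C3=C4 bond anti to the C2 aryl group that shields the neighbouring C3 terminus, so both hydroxyls arrive trans to the aryl group and C3 and C4 are set by substrate control from C2.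

Step 13
Reactants: 17 (2R,3S,4S)-2-[3,5-bis(benzyloxy)-4-methoxyphenyl]-5,6,7-trimethoxy-3,4-dihydro-2H-chromene-3,4-diol
Product: 18 (2R,3R)-2-[3,5-bis(benzyloxy)-4-methoxyphenyl]-3-hydroxy-5,6,7-trimethoxy-2,3-dihydro-4H-chromen-4-one
Conditions: activated MnO2 (15 equiv), CH2Cl2, rt
Reagents that add atoms: none
Why: Chemoselective MnO2 oxidation of the benzylic C4 carbinol, activated by the electron-rich ring A, leaves the non-activated C3 alcohol and its configuration untouched, and the resulting 2,3-trans ketol is also the thermodynamically preferred diastereomer.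

Step 14
Reactants: 18 (2R,3R)-2-[3,5-bis(benzyloxy)-4-methoxyphenyl]-3-hydroxy-5,6,7-trimethoxy-2,3-dihydro-4H-chromen-4-one
Product: 19 (2R,3R)-2-[3,5-bis(benzyloxy)-4-methoxyphenyl]-3,5,6,7-tetramethoxy-2,3-dihydro-4H-chromen-4-one
Conditions: MeI (10 equiv), Ag2O (3 equiv), 4 Å molecular sieves, CH2Cl2, rt, dark
Reagents that add atoms: iodomethane CI
Why: Purdie methylation, in which Ag2O activates iodomethane and takes up HI under near-neutral conditions, etherifies the 3-hydroxyl without the base-induced opening of ring C or enolisation that would erode C2 and C3, and the benzyl ethers keep the ring B phenols from being methylated.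

Step 15
Reactants: 19 (2R,3R)-2-[3,5-bis(benzyloxy)-4-methoxyphenyl]-3,5,6,7-tetramethoxy-2,3-dihydro-4H-chromen-4-one
Product: 20 (2R,3R)-2-(3,5-dihydroxy-4-methoxyphenyl)-3,5,6,7-tetramethoxy-2,3-dihydro-4H-chromen-4-one
Conditions: H2 (1 atm), Pd/C (10% Pd on carbon), EtOAc, rt
Reagents that add atoms: none
Why: Catalytic hydrogenolysis should cleave the two benzyl aryl ethers faster than it attacks the electron-rich aryl ketone or the cyclic benzylic C2–O1 bond, so the reaction is stopped once debenzylation is complete.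

## Compound list

1 | methyl gallate (methyl 3,4,5-trihydroxybenzoate) | COC(=O)c1cc(O)c(O)c(O)c1 | starting material
2 | methyl 3,5-dihydroxy-4-methoxybenzoate | COC(=O)c1cc(O)c(OC)c(O)c1 | intermediate
3 | methyl 3,5-bis(benzyloxy)-4-methoxybenzoate | COC(=O)c1cc(OCc2ccccc2)c(OC)c(OCc2ccccc2)c1 | intermediate
4 | [3,5-bis(benzyloxy)-4-methoxyphenyl]methanol | OCc1cc(OCc2ccccc2)c(OC)c(OCc2ccccc2)c1 | intermediate
5 | 3,5-bis(benzyloxy)-4-methoxybenzaldehyde | O=Cc1cc(OCc2ccccc2)c(OC)c(OCc2ccccc2)c1 | intermediate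
6 | triethyl phosphonoacetate | CCOC(=O)CP(=O)(OCC)OCC | starting material
7 | ethyl (2E)-3-[3,5-bis(benzyloxy)-4-methoxyphenyl]prop-2-enoate | CCOC(=O)/C=C/c1cc(OCc2ccccc2)c(OC)c(OCc2ccccc2)c1 | intermediate
8 | (2E)-3-[3,5-bis(benzyloxy)-4-methoxyphenyl]prop-2-en-1-ol | OC/C=C/c1cc(OCc2ccccc2)c(OC)c(OCc2ccccc2)c1 | intermediate
9 | (2E)-3-[3,5-bis(benzyloxy)-4-methoxyphenyl]prop-2-en-1-yl methyl carbonate | COC(=O)OC/C=C/c1cc(OCc2ccccc2)c(OC)c(OCc2ccccc2)c1 | intermediate
10 | 3,4,5-trimethoxyphenol | COc1cc(O)cc(OC)c1OC | starting material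
11 | N-[(6-hydroxy-2,3,4-trimethoxyphenyl)methylidene]-N-methylmethanaminium chloride | C[N+](C)=Cc1c(O)cc(OC)c(OC)c1OC.[Cl-] | intermediate (not isolated)
12 | 6-hydroxy-2,3,4-trimethoxybenzaldehyde | COc1cc(O)c(C=O)c(OC)c1OC | intermediate
13 | 2-ethenyl-3,4,5-trimethoxyphenol | C=Cc1c(O)cc(OC)c(OC)c1OC | intermediate
14 | lithium 2-ethenyl-3,4,5-trimethoxyphenolate | [Li+].[O-]c1cc(OC)c(OC)c(OC)c1C=C | intermediate (not isolated)
15 | 1-{[(1S)-1-[3,5-bis(benzyloxy)-4-methoxyphenyl]prop-2-en-1-yl]oxy}-2-ethenyl-3,4,5-trimethoxybenzene | C=Cc1c(O[C@@H](C=C)c2cc(OCc3ccccc3)c(OC)c(OCc3ccccc3)c2)cc(OC)c(OC)c1OC | intermediate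
16 | (2S)-2-[3,5-bis(benzyloxy)-4-methoxyphenyl]-5,6,7-trimethoxy-2H-chromene | COc1cc2c(c(OC)c1OC)C=C[C@@H](c1cc(OCc3ccccc3)c(OC)c(OCc3ccccc3)c1)O2 | intermediate
17 | (2R,3S,4S)-2-[3,5-bis(benzyloxy)-4-methoxyphenyl]-5,6,7-trimethoxy-3,4-dihydro-2H-chromene-3,4-diol | COc1cc2c(c(OC)c1OC)[C@H](O)[C@H](O)[C@@H](c1cc(OCc3ccccc3)c(OC)c(OCc3ccccc3)c1)O2 | intermediate
18 | (2R,3R)-2-[3,5-bis(benzyloxy)-4-methoxyphenyl]-3-hydroxy-5,6,7-trimethoxy-2,3-dihydro-4H-chromen-4-one | COc1cc2c(c(OC)c1OC)C(=O)[C@H](O)[C@@H](c1cc(OCc3ccccc3)c(OC)c(OCc3ccccc3)c1)O2 | intermediate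
19 | (2R,3R)-2-[3,5-bis(benzyloxy)-4-methoxyphenyl]-3,5,6,7-tetramethoxy-2,3-dihydro-4H-chromen-4-one | COc1cc2c(c(OC)c1OC)C(=O)[C@H](OC)[C@@H](c1cc(OCc3ccccc3)c(OC)c(OCc3ccccc3)c1)O2 | intermediate
20 | (2R,3R)-2-(3,5-dihydroxy-4-methoxyphenyl)-3,5,6,7-tetramethoxy-2,3-dihydro-4H-chromen-4-one | COc1cc2c(c(OC)c1OC)C(=O)[C@H](OC)[C@@H](c1cc(O)c(OC)c(O)c1)O2 | target

## Step count and risks

Total steps: 15. Longest linear sequence: 13 steps (steps 1–7 and 10–15, from methyl gallate).

Steps most likely to fail:

1. Step 10. The electron-rich branched ether may re-ionise on the catalyst, eroding enantiomeric purity and leaking to the linear ether; the ortho-substituted aryloxide may attack slowly; and the vinylphenol may oligomerise before it reacts. The fallback sets out from aldehyde 5 (with phenol 13) and comes back at 15. Vinylmagnesium bromide addition to 5 (THF, −78 °C) should give racemic 1-[3,5-bis(benzyloxy)-4-methoxyphenyl]prop-2-en-1-ol F1. Kinetic resolution with immobilised Candida antarctica lipase B and vinyl acetate is expected to acylate the (R)-enantiomer to (1R)-1-[3,5-bis(benzyloxy)-4-methoxyphenyl]prop-2-en-1-yl acetate F3 and leave (1S)-1-[3,5-bis(benzyloxy)-4-methoxyphenyl]prop-2-en-1-ol F2. F2 is converted with n-BuLi and Boc2O into tert-butyl (1S)-1-[3,5-bis(benzyloxy)-4-methoxyphenyl]prop-2-en-1-yl carbonate F4. Allylic etherification of 13 with F4 catalysed by [Cp*Ru(MeCN)3]PF6 should then proceed with net retention at the branched carbon (double inversion) and give 15.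

2. Step 13. Oxidative glycol cleavage of the cis-diol, or further dehydrogenation across C2–C3 towards the flavonol, may compete with the benzylic oxidation. The fallback sets out from chromene 16 and comes back at 19, so it also avoids step 14. Hydroboration–oxidation (BH3·THF; then NaOH, H2O2) should place boron at C3 anti to the C2 aryl group and give (2R,3S)-2-[3,5-bis(benzyloxy)-4-methoxyphenyl]-5,6,7-trimethoxy-3,4-dihydro-2H-chromen-3-ol F5. NaH/MeI methylation gives (2R,3S)-2-[3,5-bis(benzyloxy)-4-methoxyphenyl]-3,5,6,7-tetramethoxy-3,4-dihydro-2H-chromene F6. DDQ in CH2Cl2/H2O oxidises the activated benzylic C4–H to (2R,3S)-2-[3,5-bis(benzyloxy)-4-methoxyphenyl]-3,5,6,7-tetramethoxy-3,4-dihydro-2H-chromen-4-ol F7 (C4 epimer mixture). Dess–Martin periodinane with NaHCO3 then gives 19.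

3. Step 14. Retro-oxa-Michael opening of ring C on the basic silver oxide surface would scramble C2 and C3, and the hydrogen-bonded 3-hydroxyl may alkylate sluggishly. The fallback sets out from diol 17 and comes back at 19, methylating before the ketone exists. Bu2SnO (toluene, reflux, water removal) gives (2R,3R,4S)-2-[3,5-bis(benzyloxy)-4-methoxyphenyl]-5,6,7-trimethoxy-3,4-dihydro-2H-chromene-3,4-diyl dibutylstannylene acetal F8. MeI/CsF in DMF should alkylate the equatorial O3 in preference to the pseudoaxial benzylic O4 and give (2R,3S,4S)-2-[3,5-bis(benzyloxy)-4-methoxyphenyl]-3,5,6,7-tetramethoxy-3,4-dihydro-2H-chromen-4-ol F9. MnO2 or Dess–Martin periodinane then oxidises the remaining benzylic carbinol to 19.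

Further compounds

F1 | step 10 | 1-[3,5-bis(benzyloxy)-4-methoxyphenyl]prop-2-en-1-ol (racemic) | C=CC(O)c1cc(OCc2ccccc2)c(OC)c(OCc2ccccc2)c1
F2 | step 10 | (1S)-1-[3,5-bis(benzyloxy)-4-methoxyphenyl]prop-2-en-1-ol | O[C@@H](C=C)c1cc(OCc2ccccc2)c(OC)c(OCc2ccccc2)c1
F3 | step 10 | (1R)-1-[3,5-bis(benzyloxy)-4-methoxyphenyl]prop-2-en-1-yl acetate | CC(=O)O[C@H](C=C)c1cc(OCc2ccccc2)c(OC)c(OCc2ccccc2)c1
F4 | step 10 | tert-butyl (1S)-1-[3,5-bis(benzyloxy)-4-methoxyphenyl]prop-2-en-1-yl carbonate | CC(C)(C)OC(=O)O[C@@H](C=C)c1cc(OCc2ccccc2)c(OC)c(OCc2ccccc2)c1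
F5 | step 13 | (2R,3S)-2-[3,5-bis(benzyloxy)-4-methoxyphenyl]-5,6,7-trimethoxy-3,4-dihydro-2H-chromen-3-ol | COc1cc2c(c(OC)c1OC)C[C@H](O)[C@@H](c1cc(OCc3ccccc3)c(OC)c(OCc3ccccc3)c1)O2
F6 | step 13 | (2R,3S)-2-[3,5-bis(benzyloxy)-4-methoxyphenyl]-3,5,6,7-tetramethoxy-3,4-dihydro-2H-chromene | COc1cc2c(c(OC)c1OC)C[C@H](OC)[C@@H](c1cc(OCc3ccccc3)c(OC)c(OCc3ccccc3)c1)O2
F7 | step 13 | (2R,3S)-2-[3,5-bis(benzyloxy)-4-methoxyphenyl]-3,5,6,7-tetramethoxy-3,4-dihydro-2H-chromen-4-ol (C4 epimer mixture) | COc1cc2c(c(OC)c1OC)C(O)[C@H](OC)[C@@H](c1cc(OCc3ccccc3)c(OC)c(OCc3ccccc3)c1)O2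
F8 | step 14 | (2R,3R,4S)-2-[3,5-bis(benzyloxy)-4-methoxyphenyl]-5,6,7-trimethoxy-3,4-dihydro-2H-chromene-3,4-diyl dibutylstannylene acetal | COc1cc2c(c(OC)c1OC)[C@@H]1O[Sn](CCCC)(CCCC)O[C@@H]1[C@@H](c1cc(OCc3ccccc3)c(OC)c(OCc3ccccc3)c1)O2
F9 | step 14 | (2R,3S,4S)-2-[3,5-bis(benzyloxy)-4-methoxyphenyl]-3,5,6,7-tetramethoxy-3,4-dihydro-2H-chromen-4-ol | COc1cc2c(c(OC)c1OC)[C@H](O)[C@H](OC)[C@@H](c1cc(OCc3ccccc3)c(OC)c(OCc3ccccc3)c1)O2
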